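Readings and results stem from a simulated flask for an exercise; scatter was added.

At 4.00 h the cedar flask reads c(isomer of the product) 91.4%, its highest reading yet, and c(target) 4.2%.

| setting | cedar | flask |
|---|---|---|
| starting material | 20 mM | 20 mM |
| free catalyst | 2.8 mol% | 2.8 mol% |
| remark | the very flask that is asked about, followed so far |  |
| time |  | 5.0 d |

cedar run (percent of the starting material charged)

| time / h | isomer of the product / % | target / % |
|---|---|---|
| 0.667 | 68.3 | 1.9 |
| 1.50 | 88.5 | 3.0 |
| 4.00 | 91.4 | 4.2 |
| 8.00 | 88.8 | 6.5 |
| 15.0 | 85.7 | 9.5 |
| 40.0 | 78.6 | 16.3 |

(scatter of a reading: 0.3 percentage points)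



- time up to 5.0 d at which isomer of the product stands highest
- the amount of isomer of the product, in percent of the starting material charged, at that time

The two readings at 4.00 h sum to 95.6%. I call this sum the ceiling, the mass balance of the two products once the fast rise is over, and it slips just to 94.9% at 40.0 h. While the sum holds, c(isomer of the product) is the ceiling minus c(target). I put the peak between 1.50 h and 4.00 h, with c(target) midway between its two readings there, so I expect 92.0%.

The forecast says 91.6% (91.1% to 92.2%) at 0.125 d (0.09 d to 0.17 d), 0.4 percentage points below my figure, on the ground that “The peak comes where feed equals drain”.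

The flask peaks at 91.7% at 0.122 d, inside both of the forecast's ranges.

    isomer of the product ⇌ starting material (k = 0.00110 min⁻¹)
    starting material + free catalyst → spent catalyst (k = 0.570 M⁻¹ min⁻¹)
    target + free catalyst ⇌ isomer of the product + free catalyst, rate k3*[free catalyst]*[target] forward; the back reaction follows from the equilibrium constant (K = 2.30, k = 0.600 M⁻¹ min⁻¹)
    starting material ⇌ target (K = 12.0, k = 7.00 × 10⁻⁴ min⁻¹)

Each spent catalyst has taken up one starting material, so the ceiling is the charge less c(starting material) less the spent catalyst counted on the charge. At 5.00 d this flask has 2.59% starting material and 92.8% of its 2.8 mol% catalyst spent, which gives 94.8% at that time, lower than the 95.6% read at 4.00 h. The neighbour flask with 11 mol% free catalyst has 2.21% starting material and 89.6% of its catalyst spent at 5.00 d, so its ceiling comes to 87.9%. At that time the neighbour flask holds 61.2% isomer of the product and 26.7% target, after a peak of 86.6%.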